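**Retrosynthetic overview**
1. Locants: decalin C1 (quaternary carbon), C2=C3(OH)–C4(=O) (diosphenol of ring A), C4a/C8a (ring fusion), C5–C8 (ring B), C1′ (side-chain stereocentre); β is the face of H-8a, α the face of H-4a and of the C1 methyl.
2. Enabling feature: ring B carries its two oxygens at C5 and C8, 1,4 across the ring and flanking the C4a–C8a fusion. Ring B is therefore the retron of a [4+2] between a 2-silyloxydiene (C4a=C5–C6=C7) and an (E)-alkenylboronate (C8=C8a), and the chain C1–C2–C3–C4 that joins them is ring A.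
3. Key disconnection: an intramolecular Diels–Alder reaction of an acyclic triene closes rings A and B together (bonds C7–C8 and C4a–C8a) and sets C4a, C8a and C8 from the single quaternary centre C1.
4. Triene: C1 from iridium-catalysed tert-(hydroxy)prenylation of 3-(benzyloxy)propanol with isoprene monoxide; the vinyl group becomes C2–C3–C4 by hydroformylation; then ynone/glycol ketal (C4), boryl olefination (C8) and silyl dienol ether (C5).
5. After the rings: axial C5 alcohol by bulky hydride, C8–B to C8–OH, diosphenol by α-oxidation, side chain by Mitsunobu etherification and Claisen rearrangement (chirality transfer to C1′), then one global hydrogenation.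

Key step: step 11

Remark: in step 1 the (R)-ligand is assumed to give the (2S,3S)-diol; the antipodal ligand is used should the sense of induction be the opposite. The carbinol centre made there only adds bulk in step 11 and is oxidised in step 16.
Remark: compounds 1, 2, 8, 13 and 25 are taken as commercial.

**Step 1**
Reactants: 1 3-(benzyloxy)propan-1-ol; 2 isoprene monoxide (2-methyl-2-vinyloxirane, racemic)
Product: 4 (2S,3S)-5-(benzyloxy)-2-ethenyl-2-methylpentane-1,3-diol, via 3-(benzyloxy)propanal 3 (not isolated)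
Conditions: [Ir(cod)Cl]2, (R)-Tol-BINAP, 4-cyano-3-nitrobenzoic acid, allyl acetate, Cs2CO3 (preformed π-allyliridium C,O-benzoate, 5 mol%), K3PO4 (5 mol%), THF, 60 °C
Reagents that add atoms: none
Why: Transfer-hydrogenative carbonyl tert-(hydroxy)prenylation: the alcohol is dehydrogenated to aldehyde 3, the vinyl epoxide gives a π-allyliridium species, and this adds at its substituted terminus through a closed chair transition state, so the quaternary carbon (future C1) and the carbinol (anti) are set under ligand control.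

**Step 2**
Reactants: 4 diol
Product: 5 (2S,3S)-5-(benzyloxy)-1,3-bis(tert-butyldimethylsilyloxy)-2-ethenyl-2-methylpentane
Conditions: TBSOTf, 2,6-lutidine, CH2Cl2, 0 °C to rt
Reagents that add atoms: tert-butyldimethylsilyl trifluoromethanesulfonate, CC(C)(C)[Si](C)(C)OS(=O)(=O)C(F)(F)F
Why: Silylation of both hydroxyls with the silyl triflate, which also reaches the hindered secondary alcohol; no stereocentre is touched.

**Step 3**
Reactants: 5 bis-silyl ether
Product: 6 (4S,5S)-7-(benzyloxy)-5-(tert-butyldimethylsilyloxy)-4-[(tert-butyldimethylsilyloxy)methyl]-4-methylheptanal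
Conditions: Rh(acac)(CO)2 (1 mol%), Xantphos, CO/H2 (1:1, 10 bar), PhMe, 70 °C
Reagents that add atoms: carbon monoxide, [C-]#[O+]
Why: Rhodium-catalysed hydroformylation; a vinyl group on a quaternary carbon is formylated almost only at its terminus, which gives the linear aldehyde and with it the C2–C3–C4 chain.

**Step 4**
Reactants: 6 aldehyde
Product: 7 (5S,6S)-8-(benzyloxy)-6-(tert-butyldimethylsilyloxy)-5-[(tert-butyldimethylsilyloxy)methyl]-5-methyloct-1-yne
Conditions: dimethyl (1-diazo-2-oxopropyl)phosphonate, K2CO3, MeOH, 0 °C to rt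
Reagents that add atoms: dimethyl (1-diazo-2-oxopropyl)phosphonate, COP(=O)(OC)C(=[N+]=[N-])C(C)=O
Why: Seyferth–Gilbert homologation with the Ohira–Bestmann reagent turns the aldehyde into the terminal alkyne (C4≡C4a) under mild base.

**Step 5**
Reactants: 7 alkyne; 8 N-methoxy-N-methylmethacrylamide
Product: 9 (8S,9S)-11-(benzyloxy)-9-(tert-butyldimethylsilyloxy)-8-[(tert-butyldimethylsilyloxy)methyl]-2,8-dimethylundec-1-en-4-yn-3-one
Conditions: n-BuLi, THF, −78 °C; then 8, −78 to 0 °C; then aq NH4Cl
Reagents that add atoms: none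
Why: Acylation of the lithium acetylide by the Weinreb amide; the chelated tetrahedral adduct prevents over-addition and the cross-conjugated ynone forms on work-up.

**Step 6**
Reactants: 9 ynone
Product: 10 keto ketal 1-{2-[(3S,4S)-6-(benzyloxy)-4-(tert-butyldimethylsilyloxy)-3-[(tert-butyldimethylsilyloxy)methyl]-3-methylhexyl]-1,3-dioxolan-2-yl}-3-methylbut-3-en-2-one
Conditions: ethylene glycol (5 equiv), KOtBu (0.2 equiv), THF, 0 °C to rt
Reagents that add atoms: ethylene glycol, OCCO
Why: Base-catalysed double oxa-Michael addition of the diol to the ynone, which is far more electrophilic than the α-methyl enone; this puts the dioxolane on C4 and leaves the C5 isopropenyl ketone.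

**Step 7**
Reactants: 10 keto ketal
Product: 11 primary alcohol (10 with CH2OH in place of CH2OTBS)
Conditions: HF·pyridine, pyridine, THF, 0 °C
Reagents that add atoms: none
Why: Selective fluoride cleavage of the primary silyl ether; the secondary silyl ether next to the quaternary carbon is much more hindered and should survive.

**Step 8**
Reactants: 11 primary alcohol
Product: 12 aldehyde (11 with CHO in place of CH2OH; quaternary carbon and carbinol as in 4)
Conditions: Dess–Martin periodinane, NaHCO3, CH2Cl2, rt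
Reagents that add atoms: none
Why: Dess–Martin oxidation to an aldehyde that cannot enolise, so the quaternary centre is safe.

**Step 9**
Reactants: 12 aldehyde; 13 2-(dichloromethyl)-4,4,5,5-tetramethyl-1,3,2-dioxaborolane
Product: 14 (E)-alkenyl pinacolboronate (12 with (E)-CH=CH–B(pin) in place of CHO)
Conditions: CrCl2 (8 equiv), LiI (4 equiv), THF, rt
Reagents that add atoms: none
Why: Takai–Utimoto-type boryl olefination: the gem-dichromium species from 13 adds to the aldehyde and eliminates to the E-alkenylboronate, and ketone, enone and ketal are not attacked by this aldehyde-selective reagent.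

**Step 10**
Reactants: 14 alkenylboronate
Product: 15 triene, the (Z)-triethylsilyl dienol ether of 14 (a 3-methyl-2-(triethylsilyloxy)buta-1,3-dienyl group on the dioxolane carbon)
Conditions: KN(SiMe3)2, THF, −78 °C; then TESCl, −78 °C
Reagents that add atoms: chlorotriethylsilane, CC[Si](Cl)(CC)CC
Why: Kinetic enolisation at C4a, the only enolisable α-position, then O-silylation; the hindered amide base is compatible with a pinacol boronate at low temperature and gives the Z(O)-enolate, which puts C4 on the outside of the s-cis diene.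

**Step 11**
Reactants: 15 triene
Product: 17 trans-decalone boronate, via cycloadduct silyl enol ether 16 (not isolated)
Conditions: PhMe (0.01 M), BHT, 160 °C, sealed tube; cool; then Bu4NF, AcOH, THF, 0 °C to rt
Reagents that add atoms: none
Why: On heating, the Z-silyloxydiene (C4a=C5–C6=C7) and the E-alkenylboronate (C8=C8a), held together by the chain C1–C4 with its two fully substituted carbons, undergo a concerted, asynchronous, normal-demand [4+2] cycloaddition in which the nucleophilic diene terminus C4a bonds to C8a (β to boron) and C7 bonds to C8. The closest known reactions are the type 1 intramolecular Diels–Alder reaction of 1,7,9-decatrienes to trans-decalins and Diels–Alder reactions of alkenylboronic esters followed by C–B oxidation. Ring B is closed by the cycloaddition itself and ring A by the tether, with the C4a–C8a bond exo to both π-systems and the tether in a chair. C8 is set relative to C8a by the E geometry of the boronate (suprafacial addition, boron equatorial), C8a relative to C1 by the chair in which the bulky silyloxyalkyl group on C1 lies anti to the forming C4a–C8a bond and the methyl is axial, and C4a by the endo transition state (boron under the diene) that gives the trans fusion. The step needs dienophile-face selectivity, which the quaternary centre C1 secures, and trans fusion, which is also the thermodynamic outcome because C4a and C6 become epimerisable α-positions of the C5 ketone once fluoride cleaves the silyl enol ether in the same pot (6-methyl equatorial).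

**Step 12**
Reactants: 17 decalone boronate
Product: 19 decalin-5β,8β-diol ketal, via 5β-hydroxy boronate 18 (not isolated)
Conditions: LiBH(s-Bu)3, THF, −78 to −20 °C; then NaOH (3 M), H2O2 (30%), 0 °C to rt
Reagents that add atoms: hydrogen peroxide, OO
Why: The bulky borohydride attacks C5 from the equatorial direction, because the axial approach is blocked by the axial ketal oxygen on C4 and the axial hydrogens on C7 and C8a, and gives the axial 5β-alcohol; the alkaline peroxide work-up oxidises the C8–B bond with retention to the equatorial 8β-alcohol.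

**Step 13**
Reactants: 19 diol
Product: 20 5β,8β-bis(benzyl) ether
Conditions: NaH, BnBr, Bu4NI (cat.), DMF, 0 °C to rt
Reagents that add atoms: benzyl bromide, BrCc1ccccc1
Why: Williamson etherification of both secondary alkoxides; no carbonyl is present at this stage, so the alkoxides cannot fragment.

**Step 14**
Reactants: 20 bis(benzyl) ether
Product: 21 hydroxy ketone (C4 ketone, free side-chain carbinol)
Conditions: HCl (2 M aq), THF, 40 °C
Reagents that add atoms: water, O
Why: Acid hydrolysis of the dioxolane and cleavage of the silyl ether in one operation; the trans ring fusion is already the stable arrangement next to the new ketone.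

**Step 15**
Reactants: 21 hydroxy ketone
Product: 22 3β-hydroxy-4-ketone
Conditions: LiN(SiMe3)2 (3.2 equiv), THF, −78 °C; then 2-(phenylsulfonyl)-3-phenyloxaziridine, −78 °C; then aq NH4Cl
Reagents that add atoms: 2-(phenylsulfonyl)-3-phenyloxaziridine, O=S(=O)(c1ccccc1)N1OC1c1ccccc1
Why: Davis oxidation of the kinetic enolate, which forms at C3 (the only CH2 next to the ketone) and not at the hindered ring-fusion carbon; oxygen should enter anti to the axial C1 methyl (3β), and this centre is removed in the next step.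

**Step 16**
Reactants: 22 α-hydroxy ketone
Product: 24 diosphenol ketone, via ring A 3,4-dione 23 (not isolated)
Conditions: Dess–Martin periodinane (3 equiv), NaHCO3, CH2Cl2, rt
Reagents that add atoms: none
Why: Dess–Martin oxidation of both secondary alcohols gives the side-chain ketone and the 3,4-dione, which should enolise towards C2 to the diosphenol.

**Step 17**
Reactants: 25 (E)-oct-2-en-4-one
Product: 26 (R,E)-oct-2-en-4-ol
Conditions: (S)-2-methyl-CBS-oxazaborolidine (10 mol%), catecholborane, PhMe, −78 °C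
Reagents that add atoms: none
Why: Corey–Bakshi–Shibata reduction, in which the alkenyl group acts as the large substituent and hydride is delivered to the face that gives the (R)-allylic alcohol.

**Step 18**
Reactants: 24 diosphenol ketone; 26 (R,E)-oct-2-en-4-ol
Product: 27 diosphenol (S)-allyl ether (C3–O–CH(n-Bu)–CH=CH–CH3)
Conditions: PPh3, DIAD, PhMe/THF, 0 °C to rt
Reagents that add atoms: none
Why: Mitsunobu etherification of the acidic enol; SN2 displacement inverts the carbinol to the (S)-ether, and alkylation is expected on the C3 oxygen because deprotonation at the C2 methylene and attack through the unhindered C3 oxygen are both favoured over the ring-fusion side.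

**Step 19**
Reactants: 27 allyl enol ether
Product: 29 alkenyl diosphenol, via C2-alkylated 3,4-dione 28 (not isolated)
Conditions: xylene, BHT, 150 °C, sealed tube
Reagents that add atoms: none
Why: Claisen rearrangement of a diosphenol allyl ether: the chair transition state with the butyl group pseudo-equatorial transfers the (S)-carbinol chirality to (R)-C1′ with an E alkene, the allyl unit adds to C2 anti to the axial C1 methyl, and enolisation of dione 28 then removes the C2 centre.

**Step 20**
Reactants: 29 alkenyl diosphenol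
Product: 30 target compound
Conditions: H2 (1 atm), Pd(OH)2/C, EtOAc/EtOH, rt
Reagents that add atoms: none
Why: Catalytic hydrogenation saturates the disubstituted side-chain alkene and hydrogenolysis removes the three benzyl ethers, while the tetrasubstituted enol and the ketones should not be reduced.

**Compound list**
1 | 3-(benzyloxy)propan-1-ol | OCCCOCc1ccccc1 | starting material
2 | isoprene monoxide (2-methyl-2-vinyloxirane, racemic) | CC1(C=C)CO1 | starting material
3 | 3-(benzyloxy)propanal | O=CCCOCc1ccccc1 | intermediate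
4 | (2S,3S)-5-(benzyloxy)-2-ethenyl-2-methylpentane-1,3-diol | OC[C@](C)(C=C)[C@@H](O)CCOCc1ccccc1 | intermediate
5 | (2S,3S)-5-(benzyloxy)-1,3-bis(tert-butyldimethylsilyloxy)-2-ethenyl-2-methylpentane | CC(C)(C)[Si](C)(C)OC[C@](C)(C=C)[C@@H](O[Si](C)(C)C(C)(C)C)CCOCc1ccccc1 | intermediate
6 | (4S,5S)-7-(benzyloxy)-5-(tert-butyldimethylsilyloxy)-4-[(tert-butyldimethylsilyloxy)methyl]-4-methylheptanal | CC(C)(C)[Si](C)(C)OC[C@](C)(CCC=O)[C@@H](O[Si](C)(C)C(C)(C)C)CCOCc1ccccc1 | intermediate
7 | (5S,6S)-8-(benzyloxy)-6-(tert-butyldimethylsilyloxy)-5-[(tert-butyldimethylsilyloxy)methyl]-5-methyloct-1-yne | CC(C)(C)[Si](C)(C)OC[C@](C)(CCC#C)[C@@H](O[Si](C)(C)C(C)(C)C)CCOCc1ccccc1 | intermediate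
8 | N-methoxy-N-methylmethacrylamide | C=C(C)C(=O)N(C)OC | starting material
9 | (8S,9S)-11-(benzyloxy)-9-(tert-butyldimethylsilyloxy)-8-[(tert-butyldimethylsilyloxy)methyl]-2,8-dimethylundec-1-en-4-yn-3-one | CC(C)(C)[Si](C)(C)OC[C@](C)(CCC#CC(=O)C(C)=C)[C@@H](O[Si](C)(C)C(C)(C)C)CCOCc1ccccc1 | intermediate
10 | keto ketal: 1-{2-[(3S,4S)-6-(benzyloxy)-4-(tert-butyldimethylsilyloxy)-3-[(tert-butyldimethylsilyloxy)methyl]-3-methylhexyl]-1,3-dioxolan-2-yl}-3-methylbut-3-en-2-one | CC(C)(C)[Si](C)(C)OC[C@](C)(CCC1(CC(=O)C(C)=C)OCCO1)[C@@H](O[Si](C)(C)C(C)(C)C)CCOCc1ccccc1 | intermediate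
11 | primary alcohol: 10 with CH2OH in place of CH2OTBS | OC[C@](C)(CCC1(CC(=O)C(C)=C)OCCO1)[C@@H](O[Si](C)(C)C(C)(C)C)CCOCc1ccccc1 | intermediate
12 | aldehyde: 11 with CHO in place of CH2OH | O=C[C@](C)(CCC1(CC(=O)C(C)=C)OCCO1)[C@@H](O[Si](C)(C)C(C)(C)C)CCOCc1ccccc1 | intermediate
13 | 2-(dichloromethyl)-4,4,5,5-tetramethyl-1,3,2-dioxaborolane | ClC(Cl)B1OC(C)(C)C(C)(C)O1 | starting material
14 | (E)-alkenyl pinacolboronate: 12 with (E)-CH=CH–B(pin) in place of CHO | CC1(C)OB(/C=C/[C@](C)(CCC2(CC(=O)C(C)=C)OCCO2)[C@@H](O[Si](C)(C)C(C)(C)C)CCOCc2ccccc2)OC1(C)C | intermediate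
15 | triene: (Z)-triethylsilyl dienol ether of 14 | CC1(C)OB(/C=C/[C@](C)(CCC2(/C=C(O[Si](CC)(CC)CC)/C(C)=C)OCCO2)[C@@H](O[Si](C)(C)C(C)(C)C)CCOCc2ccccc2)OC1(C)C | intermediate
16 | cycloadduct: trans-fused Δ5-octalin, 4,4-ethylenedioxy, 5-OTES, 6-methyl, 8β-B(pin), 1α-methyl, 1β-[(1S)-3-(benzyloxy)-1-(tert-butyldimethylsilyloxy)propyl], H-4a α, H-8a β | C1CC2(OCCO2)[C@H]3C(O[Si](CC)(CC)CC)=C(C)C[C@@H](B4OC(C)(C)C(C)(C)O4)[C@@H]3[C@@]1(C)[C@@H](O[Si](C)(C)C(C)(C)C)CCOCc1ccccc1 | intermediate
17 | trans-decalone boronate: 16 with C5 ketone and 6β (equatorial) methyl | C1CC2(OCCO2)[C@H]3C(=O)[C@@H](C)C[C@@H](B4OC(C)(C)C(C)(C)O4)[C@@H]3[C@@]1(C)[C@@H](O[Si](C)(C)C(C)(C)C)CCOCc1ccccc1 | intermediate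
18 | 5β-hydroxy boronate: 17 with axial 5β-OH | C1CC2(OCCO2)[C@H]3[C@@H](O)[C@@H](C)C[C@@H](B4OC(C)(C)C(C)(C)O4)[C@@H]3[C@@]1(C)[C@@H](O[Si](C)(C)C(C)(C)C)CCOCc1ccccc1 | intermediate
19 | decalin-5β,8β-diol ketal: 18 with equatorial 8β-OH in place of B(pin) | C1CC2(OCCO2)[C@H]3[C@@H](O)[C@@H](C)C[C@@H](O)[C@@H]3[C@@]1(C)[C@@H](O[Si](C)(C)C(C)(C)C)CCOCc1ccccc1 | intermediate
20 | 5β,8β-bis(benzyl) ether of 19 | C1CC2(OCCO2)[C@H]3[C@@H](OCc4ccccc4)[C@@H](C)C[C@@H](OCc4ccccc4)[C@@H]3[C@@]1(C)[C@@H](O[Si](C)(C)C(C)(C)C)CCOCc1ccccc1 | intermediate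
21 | hydroxy ketone: 20 with C4 ketone and free (1S)-carbinol in the C1 side chain | C1CC(=O)[C@H]2[C@@H](OCc3ccccc3)[C@@H](C)C[C@@H](OCc3ccccc3)[C@@H]2[C@@]1(C)[C@@H](O)CCOCc1ccccc1 | intermediate
22 | 3β-hydroxy-4-ketone: 21 with equatorial 3β-OH | C1[C@@H](O)C(=O)[C@H]2[C@@H](OCc3ccccc3)[C@@H](C)C[C@@H](OCc3ccccc3)[C@@H]2[C@@]1(C)[C@@H](O)CCOCc1ccccc1 | intermediate
23 | ring A 3,4-dione with 3-(benzyloxy)propanoyl group on C1 | C1C(=O)C(=O)[C@H]2[C@@H](OCc3ccccc3)[C@@H](C)C[C@@H](OCc3ccccc3)[C@@H]2[C@@]1(C)C(=O)CCOCc1ccccc1 | intermediate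
24 | diosphenol ketone: 3-hydroxy-2-en-4-one tautomer of 23 | C1=C(O)C(=O)[C@H]2[C@@H](OCc3ccccc3)[C@@H](C)C[C@@H](OCc3ccccc3)[C@@H]2[C@@]1(C)C(=O)CCOCc1ccccc1 | intermediate
25 | (E)-oct-2-en-4-one | CCCCC(=O)/C=C/C | starting material
26 | (R,E)-oct-2-en-4-ol | C/C=C/[C@H](O)CCCC | intermediate
27 | diosphenol (S)-allyl ether: 24 with C3–O–[(S,E)-oct-2-en-4-yl] | C1=C(O[C@@H](CCCC)/C=C/C)C(=O)[C@H]2[C@@H](OCc3ccccc3)[C@@H](C)C[C@@H](OCc3ccccc3)[C@@H]2[C@@]1(C)C(=O)CCOCc1ccccc1 | intermediate
28 | C2-alkylated 3,4-dione: 2β-[(R,E)-oct-3-en-2-yl] | CCCC/C=C/[C@@H](C)[C@H]1C(=O)C(=O)[C@H]2[C@@H](OCc3ccccc3)[C@@H](C)C[C@@H](OCc3ccccc3)[C@@H]2[C@@]1(C)C(=O)CCOCc1ccccc1 | intermediate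
29 | alkenyl diosphenol: tris(benzyl) ether of the target with an (R,E)-oct-3-en-2-yl group on C2 | CCCC/C=C/[C@@H](C)C1=C(O)C(=O)[C@H]2[C@@H](OCc3ccccc3)[C@@H](C)C[C@@H](OCc3ccccc3)[C@@H]2[C@@]1(C)C(=O)CCOCc1ccccc1 | intermediate
30 | CNP0234794.3 | CCCCCC[C@@H](C)C1=C(O)C(=O)[C@H]2[C@@H](O)[C@@H](C)C[C@@H](O)[C@@H]2[C@@]1(C)C(=O)CCO | target

**Step count**
Total steps: 20. Longest linear sequence: 19 steps (steps 1–16 and 18–20); step 17 is a one-step side branch.

**Steps most likely to fail**

Step 11. The pinacol alkenylboronate is only a weakly activated dienophile, so the cycloaddition may need temperatures at which the silyl dienol ether isomerises or is lost, and the facial preference set by C1 may be low at such temperatures. The fallback replaces the boronate by a far stronger boron dienophile made in the flask. It sets out from aldehyde 12: Ohira–Bestmann homologation gives terminal alkyne F1, and enol silylation as in step 10 (the ketone is far more acidic than the alkyne) gives dienol ether alkyne F2. Hydroboration of the alkyne with Cy2BH (1 equiv, THF, 0 °C) gives dialkyl(alkenyl)borane F3, which should cyclise at 25–50 °C to borane cycloadduct F4. Oxidation (NaOH, H2O2) and then Bu4NF/AcOH give hydroxy ketone F5, and reduction with LiBH(s-Bu)3 as in step 12 returns to diol 19.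

Step 18. The dione may enolise towards the ring-fusion carbon C4a, so that the wrong enol oxygen is alkylated, and the allylic oxyphosphonium may be attacked in the SN2′ sense, which would scramble the side chain. The fallback forms the C3–O bond regiospecifically and sets out from hydroxy ketone 21. Saegusa–Ito dehydrogenation (LiN(SiMe3)2, TMSCl; then Pd(OAc)2, MeCN) gives enone F6, and α-iodination (I2, pyridine) gives iodoenone F7. Copper-catalysed C–O coupling (CuI, 3,4,7,8-tetramethyl-1,10-phenanthroline, Cs2CO3, PhMe, 80 °C) with (S,E)-oct-2-en-4-ol F8, made from 25 with the (R)-oxazaborolidine and coupled with retention, gives allyl enol ether carbinol F9. Dess–Martin oxidation of its side-chain carbinol returns to allyl ether 27.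

Step 6. The second conjugate addition may stall at the β-alkoxy enone, or the alkoxide may add to the isopropenyl ketone and start oligomerisation. The fallback builds the β-keto ketal from an ester and sets out from aldehyde 6. Roskamp homologation (ethyl diazoacetate, SnCl2, CH2Cl2) gives β-keto ester F10, and ketalisation (1,2-bis(trimethylsilyloxy)ethane, TMSOTf, −78 °C) gives ketal ester F11. Me(MeO)NH·HCl with iPrMgCl gives Weinreb amide F12, and isopropenylmagnesium bromide (THF, 0 °C) returns to keto ketal 10.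

**Further compounds**
F1 | step 11 | terminal alkyne (12 with C≡CH in place of CHO) | C#C[C@](C)(CCC1(CC(=O)C(C)=C)OCCO1)[C@@H](O[Si](C)(C)C(C)(C)C)CCOCc1ccccc1
F2 | step 11 | dienol ether alkyne ((Z)-triethylsilyl dienol ether of F1) | C#C[C@](C)(CCC1(/C=C(O[Si](CC)(CC)CC)/C(C)=C)OCCO1)[C@@H](O[Si](C)(C)C(C)(C)C)CCOCc1ccccc1
F3 | step 11 | dialkyl(alkenyl)borane ((E)-alkenyl-B(cyclohexyl)2 from F2) | C1CCCCC1B(C1CCCCC1)/C=C/[C@](C)(CCC1(/C=C(O[Si](CC)(CC)CC)/C(C)=C)OCCO1)[C@@H](O[Si](C)(C)C(C)(C)C)CCOCc1ccccc1
F4 | step 11 | borane cycloadduct (16 with B(cyclohexyl)2 in place of B(pin)) | C1CC2(OCCO2)[C@H]3C(O[Si](CC)(CC)CC)=C(C)C[C@@H](B(C4CCCCC4)C4CCCCC4)[C@@H]3[C@@]1(C)[C@@H](O[Si](C)(C)C(C)(C)C)CCOCc1ccccc1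
F5 | step 11 | hydroxy ketone (17 with 8β-OH in place of B(pin)) | C1CC2(OCCO2)[C@H]3C(=O)[C@@H](C)C[C@@H](O)[C@@H]3[C@@]1(C)[C@@H](O[Si](C)(C)C(C)(C)C)CCOCc1ccccc1
F6 | step 18 | enone (21 with C2=C3 double bond) | C1=CC(=O)[C@H]2[C@@H](OCc3ccccc3)[C@@H](C)C[C@@H](OCc3ccccc3)[C@@H]2[C@@]1(C)[C@@H](O)CCOCc1ccccc1
F7 | step 18 | iodoenone (F6 with iodine on C3) | C1=C(I)C(=O)[C@H]2[C@@H](OCc3ccccc3)[C@@H](C)C[C@@H](OCc3ccccc3)[C@@H]2[C@@]1(C)[C@@H](O)CCOCc1ccccc1
F8 | step 18 | (S,E)-oct-2-en-4-ol | C/C=C/[C@@H](O)CCCC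
F9 | step 18 | allyl enol ether carbinol (27 with the side-chain carbinol in place of the ketone) | C1=C(O[C@@H](CCCC)/C=C/C)C(=O)[C@H]2[C@@H](OCc3ccccc3)[C@@H](C)C[C@@H](OCc3ccccc3)[C@@H]2[C@@]1(C)[C@@H](O)CCOCc1ccccc1
F10 | step 6 | β-keto ester (ethyl 3-oxoalkanoate from 6) | CC(C)(C)[Si](C)(C)OC[C@](C)(CCC(=O)CC(=O)OCC)[C@@H](O[Si](C)(C)C(C)(C)C)CCOCc1ccccc1
F11 | step 6 | ketal ester (dioxolane of F10) | CC(C)(C)[Si](C)(C)OC[C@](C)(CCC1(CC(=O)OCC)OCCO1)[C@@H](O[Si](C)(C)C(C)(C)C)CCOCc1ccccc1
F12 | step 6 | Weinreb amide (from F11) | CC(C)(C)[Si](C)(C)OC[C@](C)(CCC1(CC(=O)N(C)OC)OCCO1)[C@@H](O[Si](C)(C)C(C)(C)C)CCOCc1ccccc1
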